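The 4-oxo ring (carotenoid numbering: C1 gem-dimethyl carbon, C2 and C3 methylenes, C4 carbonyl, C5 methyl-bearing CH, C6 chain-bearing CH) is read as the adduct of a 2-silyloxy-diene C3=C4(O)–C5=C6 and a 1,1-disubstituted alkene C2=C1. A catalytic enantioselective Diels–Alder reaction of an acyclic tetraenyl silyl enol ether, which already carries the C7–C11 chain, with methacrolein forms C2–C3 and C1–C6 at once, sets C6 and leaves C4 as a masked ketone. The formyl group on C1 is then reduced to the second methyl group. One adduct serves both end groups, which are joined to the C10 dialdehyde by two Wittig reactions.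

Key step: step 4

Remarks on the chemistry
- Ring atoms are numbered C1–C6 as in carotenoids throughout.
- Commercial phosphonate 4 is an E/Z mixture; the SMILES shows the E form, and the anion converges in step 2.
- Catalyst A (step 4) is made in the flask from (R)-α,α-diphenyl-2-pyrrolidinemethanol, tri(o-tolyl)boroxine (o-TolBO)3 and Tf2NH. It is the N-protonated oxazaborolidine salt Cc1ccccc1B1OC(c2ccccc2)(c2ccccc2)[C@H]2CCC[NH+]12.[N-](S(=O)(=O)C(F)(F)F)S(=O)(=O)C(F)(F)F.
- The R antipode is chosen from the accepted pre-transition-state model for α-substituted acroleins combined with an endo transition state. Should the exo mode dominate, the S antipode would deliver the same C6 configuration.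

Step 1
Reactants: 1 2,3-dimethylfuran
Product: 3 (2E)-3-methyl-4-oxopent-2-enal, via (2Z)-3-methyl-4-oxopent-2-enal 2 (not isolated)
Conditions: N-bromosuccinimide (1.1 equiv), pyridine (2 equiv), THF/acetone/H2O, −20 °C to rt
Reagents that add atoms: water, O
Why: Oxidative ring opening of the furan (bromination, hydration, ring cleavage) unmasks a cis-ene-dicarbonyl, which pyridine should isomerise to the more stable E isomer with acetyl and formyl trans.

Step 2
Reactants: 3 (2E)-3-methyl-4-oxopent-2-enal; 4 ethyl (2E)-4-(diethoxyphosphoryl)-3-methylbut-2-enoate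
Product: 5 ethyl (2E,4E,6E)-3,7-dimethyl-8-oxonona-2,4,6-trienoate
Conditions: 4, LiN(SiMe3)2, THF, −78 °C; then 3, −78 to 0 °C
Reagents that add atoms: none
Why: Horner–Wadsworth–Emmons olefination, in which the stabilised phosphonate anion should attack the aldehyde far faster than the conjugated methyl ketone and give the E alkene.

Step 3
Reactants: 5 ethyl (2E,4E,6E)-3,7-dimethyl-8-oxonona-2,4,6-trienoate
Product: 6 ethyl (2E,4E,6E)-3,7-dimethyl-8-[(triisopropylsilyl)oxy]nona-2,4,6,8-tetraenoate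
Conditions: i-Pr3SiOTf, Et3N, CH2Cl2, 0 °C to rt
Reagents that add atoms: triisopropylsilyl triflate, CC(C)[Si](OS(=O)(=O)C(F)(F)F)(C(C)C)C(C)C
Why: Soft enolisation at the acetyl CH3, the only enolisable α-position, should give the cross-conjugated 2-silyloxy-diene, whose bulky silyl group tolerates a cationic Lewis acid.

Step 4
Reactants: 6 ethyl (2E,4E,6E)-3,7-dimethyl-8-[(triisopropylsilyl)oxy]nona-2,4,6,8-tetraenoate; 7 methacrolein (2-methylprop-2-enal)
Product: 8 ethyl (2E,4E)-5-[(1S,6R)-6-formyl-2,6-dimethyl-3-[(triisopropylsilyl)oxy]cyclohex-2-en-1-yl]-3-methylpenta-2,4-dienoate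
Conditions: 7 (3 equiv), catalyst A (20 mol%), CH2Cl2, −78 to −40 °C; chromatographic removal of the minor exo diastereomer
Reagents that add atoms: none
Why: Catalyst A binds methacrolein at boron (s-trans enal, formyl C–H···O contact), and the nucleophilic CH2 terminus of the silyl enol ether (C3) attacks the β-carbon (C2) while C6 bonds to the α-carbon (C1) in an asynchronous concerted normal-demand Diels–Alder reaction, the closest known type being oxazaborolidinium-catalysed additions of 2-silyloxybutadienes to α-substituted acroleins. The six-membered ring closes in the intermolecular [4π+2π] mode, suprafacial on both partners. Regiochemistry is unambiguous because the silyloxy group at C4 ("para") and the chain at C6 ("ortho") both direct the formyl-bearing carbon to C6. C6 is controlled by the catalyst, whose carbinol aryl group shields one face of the bound enal so that the R antipode should direct the diene to the si face of the α-carbon, together with the endo orientation of the formyl group and the E geometry of C5=C6; C1 follows from the same endo rule and is erased in step 6. Site selectivity is secured because only the silyloxy-diene terminus is electron-rich, the other double bonds being deactivated by the ester and blocked at fully substituted C5. Endo and exo adducts from one catalyst antipode carry opposite configuration at C6, so the exo isomer must be removed here, before C1 loses its stereogenicity.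

Step 5
Reactants: 8 ethyl (2E,4E)-5-[(1S,6R)-6-formyl-2,6-dimethyl-3-[(triisopropylsilyl)oxy]cyclohex-2-en-1-yl]-3-methylpenta-2,4-dienoate
Product: 9 the (E)-N-tosylhydrazone of 8
Conditions: TsNHNH2 (1.05 equiv), THF, 4 Å molecular sieves, rt
Reagents that add atoms: p-toluenesulfonyl hydrazide, Cc1ccc(cc1)S(=O)(=O)NN
Why: Neutral condensation of the only aldehyde with the sulfonyl hydrazide should give the hydrazone and leave the ester and the silyl enol ether untouched.

Step 6
Reactants: 9 the (E)-N-tosylhydrazone of 8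
Product: 10 ethyl (2E,4E)-3-methyl-5-[(1R)-2,6,6-trimethyl-3-[(triisopropylsilyl)oxy]cyclohex-2-en-1-yl]penta-2,4-dienoate
Conditions: catecholborane, CHCl3, 0 °C; then NaOAc·3H2O, reflux
Reagents that add atoms: none
Why: Caglioti-type reduction in the catecholborane variant, in which hydride adds to C=N and acetate triggers loss of sulfinate and N2 to leave CH3 under non-basic conditions that should spare the enol ether, the dienoate and the doubly allylic C6–H, so that C1 becomes the gem-dimethyl carbon.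

Step 7
Reactants: 10 ethyl (2E,4E)-3-methyl-5-[(1R)-2,6,6-trimethyl-3-[(triisopropylsilyl)oxy]cyclohex-2-en-1-yl]penta-2,4-dienoate
Product: 11 (2E,4E)-3-methyl-5-[(1R)-2,6,6-trimethyl-3-[(triisopropylsilyl)oxy]cyclohex-2-en-1-yl]penta-2,4-dien-1-ol
Conditions: i-Bu2AlH (2.5 equiv), CH2Cl2, −78 °C; aqueous KNaC4H4O6 work-up
Reagents that add atoms: none
Why: 1,2-Reduction of the conjugated ester by the aluminium hydride should give the allylic alcohol while the silyl enol ether keeps C4 protected from hydride.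

Step 8
Reactants: 11 (2E,4E)-3-methyl-5-[(1R)-2,6,6-trimethyl-3-[(triisopropylsilyl)oxy]cyclohex-2-en-1-yl]penta-2,4-dien-1-ol
Product: 13 (2S,3S)-3-[(1E,3E)-5-hydroxy-3-methylpenta-1,3-dien-1-yl]-2,4,4-trimethylcyclohexan-1-one, via 2,3-cis ketone epimer 12 (not isolated)
Conditions: Bu4NF, AcOH, THF, 0 °C; then DBU (0.3 equiv), rt
Reagents that add atoms: none
Why: Fluoride cleaves the Si–O bond and protonation gives the ketone, after which base-mediated epimerisation at C5 (α to the ketone) should drive the mixture to the trans-diequatorial isomer under thermodynamic control, C6 being non-acidic once the ester is reduced.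

Step 9
Reactants: 13 (2S,3S)-3-[(1E,3E)-5-hydroxy-3-methylpenta-1,3-dien-1-yl]-2,4,4-trimethylcyclohexan-1-one
Product: 14 [(2E,4E)-3-methyl-5-[(1S,2S)-2,6,6-trimethyl-3-oxocyclohexyl]penta-2,4-dien-1-yl]triphenylphosphonium bromide
Conditions: PPh3·HBr, MeOH, rt
Reagents that add atoms: triphenylphosphine hydrobromide, Br.c1ccc(cc1)P(c1ccccc1)c1ccccc1
Why: Acid ionisation of the dienylic alcohol to a pentadienyl cation and capture by PPh3 at the primary terminus (the standard C15 phosphonium salt formation) should leave the saturated ketone untouched.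

Step 10
Reactants: 13 (2S,3S)-3-[(1E,3E)-5-hydroxy-3-methylpenta-1,3-dien-1-yl]-2,4,4-trimethylcyclohexan-1-one
Product: 15 (1S,2S,3S)-3-[(1E,3E)-5-hydroxy-3-methylpenta-1,3-dien-1-yl]-2,4,4-trimethylcyclohexan-1-ol
Conditions: NaBH4, MeOH, −40 °C; chromatography
Reagents that add atoms: none
Why: Axial hydride delivery to the conformationally fixed cyclohexanone (equatorial C5 methyl and C6 chain, no syn-axial substituent on the attack face) should give mainly the equatorial C4 alcohol trans to the C5 methyl group.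

Step 11
Reactants: 15 (1S,2S,3S)-3-[(1E,3E)-5-hydroxy-3-methylpenta-1,3-dien-1-yl]-2,4,4-trimethylcyclohexan-1-ol
Product: 16 [(2E,4E)-5-[(1S,2S,3S)-3-hydroxy-2,6,6-trimethylcyclohexyl]-3-methylpenta-2,4-dien-1-yl]triphenylphosphonium bromide
Conditions: PPh3·HBr, MeOH, rt
Reagents that add atoms: triphenylphosphine hydrobromide, Br.c1ccc(cc1)P(c1ccccc1)c1ccccc1
Why: Only the dienylic primary alcohol ionises under these conditions, so the phosphonium salt should form with the secondary ring alcohol intact.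

Step 12
Reactants: 14 [(2E,4E)-3-methyl-5-[(1S,2S)-2,6,6-trimethyl-3-oxocyclohexyl]penta-2,4-dien-1-yl]triphenylphosphonium bromide; 17 (2E,4E,6E)-2,7-dimethylocta-2,4,6-trienedial
Product: 19 (2E,4E,6E,8E,10E,12E)-2,7,11-trimethyl-13-[(1S,2S)-2,6,6-trimethyl-3-oxocyclohexyl]trideca-2,4,6,8,10,12-hexaenal, via 8Z isomer 18 (not isolated)
Conditions: 17 (3 equiv), NaOMe added slowly, CH2Cl2/MeOH, 0 °C; then heptane, 90 °C, dark
Reagents that add atoms: none
Why: Wittig olefination of the semi-stabilised allylic ylide with one formyl group of the dialdehyde (used in excess, the saturated ketone being far less reactive), after which the hindered cis alkene should equilibrate thermally to E.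

Step 13
Reactants: 19 (2E,4E,6E,8E,10E,12E)-2,7,11-trimethyl-13-[(1S,2S)-2,6,6-trimethyl-3-oxocyclohexyl]trideca-2,4,6,8,10,12-hexaenal; 16 [(2E,4E)-5-[(1S,2S,3S)-3-hydroxy-2,6,6-trimethylcyclohexyl]-3-methylpenta-2,4-dien-1-yl]triphenylphosphonium bromide
Product: 21 all-E (4S,5S,6S,5'S,6'S)-4-hydroxy-5,6,5',6'-tetrahydro-β,β-caroten-4'-one, via 11Z isomer 20 (not isolated)
Conditions: 16 (1.3 equiv), NaOMe, CH2Cl2/MeOH, rt; then heptane, reflux, dark; crystallisation
Reagents that add atoms: none
Why: Second Wittig olefination, which tolerates the free hydroxyl and the ketone, followed by thermal isomerisation of the hindered cis alkene, should give the all-E target.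

Compound list
1 | 2,3-dimethylfuran | Cc1occc1C | starting material
2 | (2Z)-3-methyl-4-oxopent-2-enal | CC(=O)/C(C)=C\C=O | intermediate
3 | (2E)-3-methyl-4-oxopent-2-enal | CC(=O)/C(C)=C/C=O | intermediate
4 | ethyl (2E)-4-(diethoxyphosphoryl)-3-methylbut-2-enoate (triethyl 3-methyl-4-phosphonocrotonate) | CCOC(=O)/C=C(C)/CP(=O)(OCC)OCC | starting material
5 | ethyl (2E,4E,6E)-3,7-dimethyl-8-oxonona-2,4,6-trienoate | CCOC(=O)/C=C(C)/C=C/C=C(C)/C(C)=O | intermediate
6 | ethyl (2E,4E,6E)-3,7-dimethyl-8-[(triisopropylsilyl)oxy]nona-2,4,6,8-tetraenoate | CCOC(=O)/C=C(C)/C=C/C=C(C)/C(=C)O[Si](C(C)C)(C(C)C)C(C)C | intermediate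
7 | methacrolein | CC(=C)C=O | starting material
8 | ethyl (2E,4E)-5-[(1S,6R)-6-formyl-2,6-dimethyl-3-[(triisopropylsilyl)oxy]cyclohex-2-en-1-yl]-3-methylpenta-2,4-dienoate (formyl cis to the side chain) | CCOC(=O)/C=C(C)/C=C/[C@H]1C(C)=C(O[Si](C(C)C)(C(C)C)C(C)C)CC[C@@]1(C)C=O | intermediate
9 | (E)-N-tosylhydrazone of 8 | CCOC(=O)/C=C(C)/C=C/[C@H]1C(C)=C(O[Si](C(C)C)(C(C)C)C(C)C)CC[C@@]1(C)/C=N/NS(=O)(=O)c1ccc(C)cc1 | intermediate
10 | ethyl (2E,4E)-3-methyl-5-[(1R)-2,6,6-trimethyl-3-[(triisopropylsilyl)oxy]cyclohex-2-en-1-yl]penta-2,4-dienoate | CCOC(=O)/C=C(C)/C=C/[C@H]1C(C)=C(O[Si](C(C)C)(C(C)C)C(C)C)CCC1(C)C | intermediate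
11 | (2E,4E)-3-methyl-5-[(1R)-2,6,6-trimethyl-3-[(triisopropylsilyl)oxy]cyclohex-2-en-1-yl]penta-2,4-dien-1-ol | OC/C=C(C)/C=C/[C@H]1C(C)=C(O[Si](C(C)C)(C(C)C)C(C)C)CCC1(C)C | intermediate
12 | (2R,3S)-3-[(1E,3E)-5-hydroxy-3-methylpenta-1,3-dien-1-yl]-2,4,4-trimethylcyclohexan-1-one (2,3-cis) | OC/C=C(C)/C=C/[C@H]1[C@@H](C)C(=O)CCC1(C)C | intermediate
13 | (2S,3S)-3-[(1E,3E)-5-hydroxy-3-methylpenta-1,3-dien-1-yl]-2,4,4-trimethylcyclohexan-1-one (2,3-trans) | OC/C=C(C)/C=C/[C@H]1[C@H](C)C(=O)CCC1(C)C | intermediate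
14 | [(2E,4E)-3-methyl-5-[(1S,2S)-2,6,6-trimethyl-3-oxocyclohexyl]penta-2,4-dien-1-yl]triphenylphosphonium bromide | [Br-].CC(/C=C/[C@H]1[C@H](C)C(=O)CCC1(C)C)=C\C[P+](c1ccccc1)(c1ccccc1)c1ccccc1 | intermediate
15 | (1S,2S,3S)-3-[(1E,3E)-5-hydroxy-3-methylpenta-1,3-dien-1-yl]-2,4,4-trimethylcyclohexan-1-ol | OC/C=C(C)/C=C/[C@H]1[C@H](C)[C@@H](O)CCC1(C)C | intermediate
16 | [(2E,4E)-5-[(1S,2S,3S)-3-hydroxy-2,6,6-trimethylcyclohexyl]-3-methylpenta-2,4-dien-1-yl]triphenylphosphonium bromide | [Br-].CC(/C=C/[C@H]1[C@H](C)[C@@H](O)CCC1(C)C)=C\C[P+](c1ccccc1)(c1ccccc1)c1ccccc1 | intermediate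
17 | (2E,4E,6E)-2,7-dimethylocta-2,4,6-trienedial | O=C/C(C)=C/C=C/C=C(C)/C=O | starting material
18 | (2E,4E,6E,8Z,10E,12E)-2,7,11-trimethyl-13-[(1S,2S)-2,6,6-trimethyl-3-oxocyclohexyl]trideca-2,4,6,8,10,12-hexaenal | O=C/C(C)=C/C=C/C=C(C)/C=C\C=C(C)\C=C\[C@H]1[C@H](C)C(=O)CCC1(C)C | intermediate
19 | (2E,4E,6E,8E,10E,12E)-2,7,11-trimethyl-13-[(1S,2S)-2,6,6-trimethyl-3-oxocyclohexyl]trideca-2,4,6,8,10,12-hexaenal | O=C/C(C)=C/C=C/C=C(C)/C=C/C=C(C)/C=C/[C@H]1[C@H](C)C(=O)CCC1(C)C | intermediate
20 | (11Z)-isomer of the target | CC(/C=C\C=C(C)\C=C\[C@H]1[C@H](C)[C@@H](O)CCC1(C)C)=C\C=C\C=C(C)\C=C\C=C(C)\C=C\[C@H]1[C@H](C)C(=O)CCC1(C)C | intermediate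
21 | all-E (4S,5S,6S,5'S,6'S)-4-hydroxy-5,6,5',6'-tetrahydro-β,β-caroten-4'-one | CC(/C=C/C=C(C)/C=C/[C@H]1[C@H](C)[C@@H](O)CCC1(C)C)=C\C=C\C=C(C)\C=C\C=C(C)\C=C\[C@H]1[C@H](C)C(=O)CCC1(C)C | target

Total step count: 13. Longest linear sequence: 11 steps (steps 1–9, 12, 13; the hydroxy branch through steps 10 and 11 is equally long).

Steps most likely to fail

Step 4. The cationic boron catalyst may be sequestered by the trienoate, or the enal may add at another site of the polyene. Endo/exo discrimination may also be too low, which would erode the configurational purity at C6 once C1 is made symmetric. The fallback builds the ring on a shorter diene and attaches the chain afterwards; it sets out from 3 and comes back at 10. Wittig reaction of 3 with Ph3P=CHCO2Et should give ethyl (2E,4E)-5-methyl-6-oxohepta-2,4-dienoate F1. Silylation with i-Pr3SiOTf/Et3N should give the trienyl silyl enol ether F2. Cycloaddition with 7 under catalyst A should give the formyl cyclohexene F3, in which only one remote double bond competes. Tosylhydrazone F4 and catecholborane/NaOAc reduction should give the gem-dimethyl acrylate F5. Me(MeO)NH·HCl/AlMe3 should give the Weinreb amide F6 and MeMgBr the methyl ketone F7. Horner–Wadsworth–Emmons reaction of F7 with triethyl phosphonoacetate/NaH should then give 10.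

Step 6. Hydride transfer to the neopentyl hydrazone may be incomplete, or catecholborane may compete by reducing the dienoate. The fallback replaces the hydrazone route by radical deoxygenation; it sets out from 8 and comes back at 10. NaBH4 in MeOH at 0 °C should reduce the aldehyde to the neopentyl alcohol F8. PhOC(S)Cl/pyridine/DMAP should give the phenyl thionocarbonate F9. Barton–McCombie reduction (Bu3SnH, AIBN, toluene, 110 °C) should then give 10.

Step 2. The phosphonate anion may enolise the methyl ketone or add in a conjugate sense to the doubly activated ene-dicarbonyl 3, causing oligomerisation. The fallback forms the C5=C6 bond last by aldol condensation and avoids 3; it sets out from 4 and comes back at 5. Horner–Wadsworth–Emmons reaction of 4 with 2,2-dimethoxyacetaldehyde should give the acetal F10. Aqueous formic acid should unmask ethyl (2E,4E)-3-methyl-6-oxohexa-2,4-dienoate F11. Acid-catalysed crossed aldol condensation of F11 with butan-2-one (dry HCl, reacting at its methylene carbon) should give 5.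

Further compounds
F1 | step 4 | ethyl (2E,4E)-5-methyl-6-oxohepta-2,4-dienoate | CCOC(=O)/C=C/C=C(C)/C(C)=O
F2 | step 4 | ethyl (2E,4E)-5-methyl-6-[(triisopropylsilyl)oxy]hepta-2,4,6-trienoate | CCOC(=O)/C=C/C=C(C)/C(=C)O[Si](C(C)C)(C(C)C)C(C)C
F3 | step 4 | ethyl (2E)-3-[(1S,6R)-6-formyl-2,6-dimethyl-3-[(triisopropylsilyl)oxy]cyclohex-2-en-1-yl]prop-2-enoate | CCOC(=O)/C=C/[C@H]1C(C)=C(O[Si](C(C)C)(C(C)C)C(C)C)CC[C@@]1(C)C=O
F4 | step 4 | (E)-N-tosylhydrazone of F3 | CCOC(=O)/C=C/[C@H]1C(C)=C(O[Si](C(C)C)(C(C)C)C(C)C)CC[C@@]1(C)/C=N/NS(=O)(=O)c1ccc(C)cc1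
F5 | step 4 | ethyl (2E)-3-[(1R)-2,6,6-trimethyl-3-[(triisopropylsilyl)oxy]cyclohex-2-en-1-yl]prop-2-enoate | CCOC(=O)/C=C/[C@H]1C(C)=C(O[Si](C(C)C)(C(C)C)C(C)C)CCC1(C)C
F6 | step 4 | (2E)-N-methoxy-N-methyl-3-[(1R)-2,6,6-trimethyl-3-[(triisopropylsilyl)oxy]cyclohex-2-en-1-yl]prop-2-enamide | CON(C)C(=O)/C=C/[C@H]1C(C)=C(O[Si](C(C)C)(C(C)C)C(C)C)CCC1(C)C
F7 | step 4 | (3E)-4-[(1R)-2,6,6-trimethyl-3-[(triisopropylsilyl)oxy]cyclohex-2-en-1-yl]but-3-en-2-one | CC(=O)/C=C/[C@H]1C(C)=C(O[Si](C(C)C)(C(C)C)C(C)C)CCC1(C)C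
F8 | step 6 | ethyl (2E,4E)-5-[(1R,6R)-6-(hydroxymethyl)-2,6-dimethyl-3-[(triisopropylsilyl)oxy]cyclohex-2-en-1-yl]-3-methylpenta-2,4-dienoate | CCOC(=O)/C=C(C)/C=C/[C@H]1C(C)=C(O[Si](C(C)C)(C(C)C)C(C)C)CC[C@@]1(C)CO
F9 | step 6 | O-phenyl thionocarbonate of F8 | CCOC(=O)/C=C(C)/C=C/[C@H]1C(C)=C(O[Si](C(C)C)(C(C)C)C(C)C)CC[C@@]1(C)COC(=S)Oc1ccccc1
F10 | step 2 | ethyl (2E,4E)-6,6-dimethoxy-3-methylhexa-2,4-dienoate | CCOC(=O)/C=C(C)/C=C/C(OC)OC
F11 | step 2 | ethyl (2E,4E)-3-methyl-6-oxohexa-2,4-dienoate | CCOC(=O)/C=C(C)/C=C/C=O
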